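A closed, stirred vessel at constant temperature and volume holds substrate, which on the list of suspects turns into an intermediate that two nucleophiles and solvolysis may take up.

| flask | substrate | first nucleophile | second nucleophile | protic impurity | remark | time |
|---|---|---|---|---|---|---|
| birch | 0.99 M | 1.78 M | 1.09 M | 0.0198 M | the very flask that is asked about, followed so far |  |
| oak | 0.99 M | 1.78 M | 1.6 M | 0.0198 M | run made earlier |  |
| flask | 0.99 M | 1.78 M | 1.09 M | 0.0198 M |  | 15 d |

- birch (time / d: other capture product / %, target / %, substrate / %): 0.625: 6.7, 1.9, 73.8; 1.67: 13.1, 3.5, 45.3; 3.00: 16.5, 4.1, 24.3; 5.00: 20.1, 4.0, 9.4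
- oak (time / d: other capture product / %, target / %, substrate / %): 1.25: 13.7, 3.1, 55.1; 3.00: 23.1, 3.6, 24.1; 6.00: 28.5, 3.9, 4.7; 15.0: 30.2, 4.6, 0.6

(standard deviation of a reading: 0.5 percentage points)

- ratio of other capture product to target at 4.0 h
- ratio of other capture product to target at 30 h
- ratio of other capture product to target at 15 d
- which of other capture product and target there is more of at 15 d

- on the list of suspects stand: second nucleophile + intermediate -> other capture product; substrate -> intermediate; second nucleophile + protic impurity -> quenched reagent; first nucleophile + intermediate -> target; 2 first nucleophile -> homo dimer; intermediate -> solvolysis product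

On the list of suspects, other capture product and target both form from the intermediate, so its concentration cancels from their rate ratio, which goes as [second nucleophile]/[first nucleophile]. In logarithms, at the same time and the same charge of first nucleophile, the product ratio should then rise one decade per decade of [second nucleophile]. Birch and oak test this at 3.00 d: their charges lie 0.167 decades apart, their read ratios 0.203.

Both runs share the substrate and first nucleophile charges, 0.99 M and 1.78 M, so these carry over unchanged. Protic impurity can take 0.00796 decades off [second nucleophile], which can be dropped. The scatter of 0.5 percentage points falls on oak's last target reading of 4.6% and on its last other capture product reading of 30.2%, a larger reading, so the target has to be known well. Oak's target readings at 6.00 d and 15.0 d average 4.25%.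

With oak's final other capture product and charge, that mean gives 4.44 L mol⁻¹: the capture gain, the ratio at 15.0 d per unit of second nucleophile charged, the other charges held. For birch at 15 d this reckoning of mine gives 4.84, which puts other capture product 0.685 decades ahead of target.

The forecast gives 2.8, 3.6 and 5.1, with other capture product ahead, on this ground: “The first nucleophile is evidently being lost to homo dimer, with a half-life of about 1.5 days.” Its end ratio is higher than the reckoning here.

The flask gives 2.38 at 4.0 h, 3.57 at 30 h and 5.43 at 15 d, with other capture product ahead, at 22.7% against 4.17% of target.

    second nucleophile + intermediate → other capture product (k = 1.30 L mol⁻¹ min⁻¹)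
    substrate → intermediate (k = 3.30 × 10⁻⁴ min⁻¹)
    second nucleophile + protic impurity → quenched reagent (k = 0.0430 L mol⁻¹ min⁻¹)
    first nucleophile + intermediate → target (k = 0.370 L mol⁻¹ min⁻¹)
    2 first nucleophile → homo dimer (k = 3.20 × 10⁻⁴ L mol⁻¹ min⁻¹)
    intermediate → solvolysis product (k = 4.00 min⁻¹)

Birch's result puts its capture gain at 4.98 L mol⁻¹, against 4.44 L mol⁻¹ read from oak. The neighbour charged with 2.7 M of second nucleophile stands 0.394 decades above birch, so the gain read from oak gives it 12.0. That neighbour reaches 14.0 at 15 d, a gain of 5.19 L mol⁻¹, with other capture product at 43.0% and target at 3.08%.

The earlier runs and the new flask are simulated from invented constants; noise was put on by code.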